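**Retrosynthetic overview**

Ring numbering used throughout: C1 (tiglate carbinol), C2 (isopropyl), C3 (acyloxy), C4–C5 (epoxide, methyl on C5), C6, C7, C8=C9 (methyl on C9), C10 (free carbinol). The carbocycle C1–C10 with the isopropyl on C2 and the methyls on C5 and C9 is an uncut head-to-tail farnesyl chain whose two ends meet at C2–C3; the strategy rests on this.
Late disconnections: C10–OH from the C10 enone; C3 and C1 esters from acid chlorides (Evans syn-aldol acid, tigloyl chloride); C1–O by α′-oxidation of the enone; C10–O and C3–O by cytochrome P450 allylic hydroxylation; oxirane by C3–OH-directed epoxidation of C4=C5.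
Core disconnection: C2–C3, by class-one terpene-cyclase closure of (2E,6E)-farnesyl diphosphate to (S)-germacrene A, which sets C2.
Ring order: ten-membered carbocycle first (step 3), oxirane second (step 6).

Key step: step 3

Assumption (chemistry): farnesyl diphosphate is drawn as the free acid and handled as its ammonium salt, and the C10 carbinol formed in step 7 is drawn as one epimer, either epimer serving because C10 is oxidised in step 8.

Step 1
Reactants: 1 (2E,6E)-farnesol
Product: 2 (2E,6E)-farnesyl chloride
Conditions: NCS, Me2S, CH2Cl2, −40 to 0 °C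
Reagents that add atoms: N-chlorosuccinimide, ClN1C(=O)CCC1=O
Why: Corey–Kim chlorination converts the primary allylic alcohol into the chloride through an alkoxysulfonium salt under neutral conditions, so neither allylic transposition nor E/Z isomerisation is expected.

Step 2
Reactants: 2 (2E,6E)-farnesyl chloride
Product: 3 (2E,6E)-farnesyl diphosphate
Conditions: (Bu4N)3HP2O7, MeCN, 20 °C; cation exchange to the NH4+ form; cellulose chromatography
Reagents that add atoms: tris(tetrabutylammonium) hydrogen diphosphate, CCCC[N+](CCCC)(CCCC)CCCC.CCCC[N+](CCCC)(CCCC)CCCC.CCCC[N+](CCCC)(CCCC)CCCC.OP(=O)([O-])OP(=O)([O-])[O-]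
Why: SN2 displacement of the primary allylic chloride by the diphosphate anion in a dipolar aprotic solvent is the standard way to allylic diphosphates and leaves the 2E alkene intact.

Step 3
Reactants: 3 (2E,6E)-farnesyl diphosphate
Product: 4 (S)-germacrene A
Conditions: recombinant (S)-selective germacrene A synthase (class-one cyclase of the aristolochene-synthase family, variant that releases the germacrene), MgCl2, HEPES buffer pH 7.5, dithiothreitol, pentane overlay, 25 °C, dark
Reagents that add atoms: none
Why: The divalent magnesium ions bound to the aspartate-rich motifs of the class-one cyclase ionise the allylic diphosphate of 3 to the (2E,6E)-farnesyl cation, C10 of the distal alkene attacks C1 (farnesyl numbering; these are C2 and C3 of the ring) to form the C2–C3 bond, and a methyl proton is lost from the resulting tertiary cation to give the isopropenyl group. The closest known reaction is this very one, the terpene-synthase cyclisation of farnesyl diphosphate to germacrene A. The ten-membered carbocycle is closed in a cation–olefin 1,10-closure in which the alkene reacts in the Markovnikov sense through C10, so that the cationic carbon stays outside the ring. The only new stereocentre, C2, is controlled by the enzyme, which presents one face of the C10=C11 alkene to C1; cyclases of the aristolochene-synthase family form the (S) enantiomer, and a variant lacking the reprotonating residue releases it instead of carrying it on to the eudesmane cation. The step needs 1,10- rather than 1,6- or 1,11-closure and retention of both E alkenes, which the substrate secures because the 2E allyl cation cannot reach C6, because attack through C10 gives the tertiary and not the secondary cation, and because no isomerisation to the nerolidyl system is involved. The hydrocarbon is taken up by the pentane layer as it forms and is kept cold and acid-free, since it undergoes Cope rearrangement on warming and transannular cyclisation with acid.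

Step 4
Reactants: 4 (S)-germacrene A
Product: 5 (S)-dihydrogermacrene A, (2S,4E,8E)-2-isopropyl-5,9-dimethylcyclodeca-4,8-diene in route numbering
Conditions: H2 (1 atm), RhCl(PPh3)3 (5 mol%), benzene, 15 °C
Reagents that add atoms: none
Why: Homogeneous hydrogenation with RhCl(PPh3)3 saturates the 1,1-disubstituted isopropenyl alkene far faster than the two trisubstituted ring alkenes and runs neutral and cold, so C2 and the 1,5-diene stay untouched.

Step 5
Reactants: 5 (S)-dihydrogermacrene A
Product: 6 (2R,3S,4E,8E)-2-isopropyl-5,9-dimethylcyclodeca-4,8-dien-3-ol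
Conditions: cytochrome P450 BM3 (CYP102A1) variant selected from an active-site library for the C3 methylene, air, NADP+ (cat.), phosphite dehydrogenase, Na2HPO3, potassium phosphate buffer pH 8.0, 2-hydroxypropyl-β-cyclodextrin, 25 °C
Reagents that add atoms: dioxygen, O=O
Why: Cytochrome P450 allylic hydroxylation (hydrogen abstraction by the oxoiron species and oxygen rebound with retention) at this methylene of the germacrene ring is the reaction of the costunolide-synthase class of enzymes, and a BM3 variant chosen by screening should hold 5 with one C3 hydrogen over the iron, which fixes both the site and the (3S) configuration.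

Step 6
Reactants: 6 (2R,3S)-allylic alcohol
Product: 7 (2R,3S,4R,5R,8E)-4,5-epoxy-2-isopropyl-5,9-dimethylcyclodec-8-en-3-ol
Conditions: Ti(OiPr)4 (1.0 equiv), tBuOOH (1.5 equiv, in decane), 4 Å molecular sieves, CH2Cl2, −20 °C
Reagents that add atoms: tert-butyl hydroperoxide, CC(C)(C)OO
Why: Titanium-alkoxide-directed epoxidation acts only on the allylic-alcohol alkene C4=C5 and not on C8=C9, and with the C3–H held in the alkene plane by A1,3 strain against the C5 methyl the bound peroxide is delivered to the open face on which the hydroxyl lies while ring carbon C2 covers the other, which gives the threo epoxy alcohol (4R,5R).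

Step 7
Reactants: 7 epoxy alcohol
Product: 8 (2R,3S,4R,5R,8E,10S)-4,5-epoxy-2-isopropyl-5,9-dimethylcyclodec-8-ene-3,10-diol
Conditions: cytochrome P450 BM3 (CYP102A1) variant of the lineage that hydroxylates germacranolide epoxides, air, NADP+ (cat.), phosphite dehydrogenase, Na2HPO3, potassium phosphate buffer pH 8.0, 2% DMSO, 25 °C
Reagents that add atoms: dioxygen, O=O
Why: Engineered BM3 variants are known to hydroxylate germacrene 4,5-epoxides that keep one ring alkene at the ring methylene next to the methyl-bearing alkene carbon (here C10), and 7 presents the same epoxide–alkene array, the only other activated positions being C7 and the C9 methyl.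

Step 8
Reactants: 8 epoxy diol
Product: 9 (2R,3S,4R,5R,8E)-4,5-epoxy-3-hydroxy-2-isopropyl-5,9-dimethylcyclodec-8-en-10-one
Conditions: activated MnO2 (15 equiv), CH2Cl2, 20 °C
Reagents that add atoms: none
Why: Activated MnO2 oxidises only the allylic carbinol at C10 to the enone and leaves the non-allylic C3 carbinol, the epoxide and the alkene geometry alone.

Step 9
Reactants: 9 hydroxy enone
Product: 10 (2R,3S,4R,5R,8E)-4,5-epoxy-2-isopropyl-5,9-dimethyl-3-(triethylsilyloxy)cyclodec-8-en-10-one
Conditions: Et3SiCl, imidazole, DMAP (cat.), DMF, 0 to 20 °C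
Reagents that add atoms: chlorotriethylsilane, CC[Si](Cl)(CC)CC
Why: Silylation of the only free hydroxyl masks C3–OH against alkoxide formation and Payne rearrangement in the enolate step, and the triethylsilyl ether can later be removed without acid strong enough to open the epoxide.

Step 10
Reactants: 10 silyl ether enone
Product: 12 (1S,2S,3S,4R,5R,8E)-4,5-epoxy-1-hydroxy-2-isopropyl-5,9-dimethyl-3-(triethylsilyloxy)cyclodec-8-en-10-one, via potassium enolate 11 (not isolated)
Conditions: KN(SiMe3)2 (1.2 equiv), THF, −78 °C; 2-(phenylsulfonyl)-3-phenyloxaziridine, −78 °C; AcOH quench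
Reagents that add atoms: 2-(phenylsulfonyl)-3-phenyloxaziridine, O=S(=O)(c1ccccc1)N1OC1c1ccccc1
Why: Kinetic deprotonation of the enone by the hindered amide removes an α′ proton at C1 to give the cross-conjugated enolate, and Davis oxidation should transfer oxygen to the enolate face away from the ring bond C2–C3, the C2–H lying in the enolate plane to avoid A1,3 strain, so that the new C1–O bond is syn to the isopropyl group in the zigzag C10–C1–C2–C3, which is (1S).

Step 11
Reactants: 12 (1S)-ketol; 13 tigloyl chloride
Product: 14 (1S,2S,3S,4R,5R,8E)-4,5-epoxy-2-isopropyl-5,9-dimethyl-10-oxo-3-(triethylsilyloxy)cyclodec-8-en-1-yl (E)-2-methylbut-2-enoate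
Conditions: pyridine, DMAP (0.3 equiv), CH2Cl2, 0 to 20 °C
Reagents that add atoms: tigloyl chloride 13, C/C=C(\C)C(Cl)=O
Why: DMAP-catalysed acylation of the single free hydroxyl by the acid chloride forms the C1 tiglate without touching the stereocentre, and the E enoate is the stable isomer.

Step 12
Reactants: 14 silyl ether tiglate
Product: 15 (1S,2R,3S,4R,5R,8E)-4,5-epoxy-3-hydroxy-2-isopropyl-5,9-dimethyl-10-oxocyclodec-8-en-1-yl (E)-2-methylbut-2-enoate
Conditions: HF·pyridine, pyridine, THF, 0 °C
Reagents that add atoms: none
Why: Buffered fluoride desilylation cleaves the triethylsilyl ether by attack at silicon, without an alkoxide that could move the tiglate and without acid that could open the trisubstituted epoxide.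

Step 13
Reactants: 16 (R)-4-benzyl-3-propanoyl-1,3-oxazolidin-2-one; 17 acetaldehyde
Product: 19 (R)-4-benzyl-3-[(2R,3S)-3-hydroxy-2-methylbutanoyl]-1,3-oxazolidin-2-one, via boron enolate 18 (not isolated)
Conditions: Bu2BOTf, iPr2NEt, CH2Cl2, 0 °C; 17, −78 to 0 °C; pH 7 buffer, MeOH, 30% H2O2
Reagents that add atoms: acetaldehyde 17, CC=O
Why: In this Evans syn aldol the Z boron enolate reacts through a chair Zimmerman–Traxler transition state with the aldehyde on the enolate face opposite the benzyl group of the dipole-opposed (R)-auxiliary, which sets (2R,3S).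

Step 14
Reactants: 19 aldol adduct
Product: 21 (2R,3S)-3-hydroxy-2-methylbutanoic acid, via peroxy acid 20 (not isolated)
Conditions: LiOH, 30% H2O2, THF/H2O, 0 °C; Na2SO3; HCl to pH 2
Reagents that add atoms: hydrogen peroxide, OO
Why: Lithium hydroperoxide attacks the exocyclic imide carbonyl selectively and at 0 °C causes neither retro-aldol cleavage nor epimerisation at C2, and sulfite reduces the peroxy acid to the acid.

Step 15
Reactants: 21 hydroxy acid
Product: 22 (2R,3S)-3-acetoxy-2-methylbutanoic acid
Conditions: Ac2O, pyridine, DMAP (cat.), CH2Cl2, 0 to 20 °C; aqueous work-up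
Reagents that add atoms: acetic anhydride, CC(=O)OC(C)=O
Why: Acetylation of the secondary hydroxyl is a plain acyl transfer that does not involve the stereocentres, and any mixed anhydride at the carboxyl group is hydrolysed in the aqueous work-up.

Step 16
Reactants: 22 acetoxy acid
Product: 23 (2R,3S)-3-acetoxy-2-methylbutanoyl chloride
Conditions: (COCl)2, DMF (cat.), CH2Cl2, 0 to 20 °C; evaporation
Reagents that add atoms: oxalyl chloride, ClC(=O)C(Cl)=O
Why: The chloroiminium catalyst formed from DMF converts the acid into the acid chloride in the absence of base, so that neither ketene formation with loss of the C2 configuration nor β-elimination of acetate is expected.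

Step 17
Reactants: 15 hydroxy ketone tiglate; 23 acid chloride
Product: 24 (1S,2R,3S,4R,5R,8E)-4,5-epoxy-2-isopropyl-5,9-dimethyl-1-[(E)-2-methylbut-2-enoyloxy]-10-oxocyclodec-8-en-3-yl (2R,3S)-3-acetoxy-2-methylbutanoate
Conditions: pyridine, DMAP (0.2 equiv), CH2Cl2, −20 to 0 °C
Reagents that add atoms: (2R,3S)-3-acetoxy-2-methylbutanoyl chloride 23, ClC(=O)[C@H](C)[C@H](C)OC(C)=O
Why: DMAP-catalysed acylation of the hindered C3 carbinol by the acid chloride, with only the weak base pyridine and at low temperature, should outrun ketene formation and acetate elimination, and the ketone at C10 keeps that oxygen from competing.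

Step 18
Reactants: 24 keto diester
Product: 25 CNP0332554.1, (1S,2S,3S,4R,5R,8E,10R)-4,5-epoxy-10-hydroxy-2-isopropyl-5,9-dimethyl-1-[(E)-2-methylbut-2-enoyloxy]cyclodec-8-en-3-yl (2R,3S)-3-acetoxy-2-methylbutanoate
Conditions: NaBH4, CeCl3·7H2O, MeOH/THF, −78 °C
Reagents that add atoms: none
Why: Luche reduction adds hydride 1,2 to the enone without touching esters, epoxide or enoate, and hydride should enter from the open face of the carbonyl with the C1–O bond eclipsing C=O and ring carbon C2 covering the other face, which places the new hydroxyl anti to the C1 tiglate in the zigzag C9–C10–C1–C2 and gives (10R).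

**Compound list**

1 | (2E,6E)-farnesol | CC(C)=CCC/C(C)=C/CC/C(C)=C/CO | starting material
2 | (2E,6E)-farnesyl chloride | CC(C)=CCC/C(C)=C/CC/C(C)=C/CCl | intermediate
3 | (2E,6E)-farnesyl diphosphate (free-acid form; handled as ammonium salt) | CC(C)=CCC/C(C)=C/CC/C(C)=C/COP(O)(=O)OP(O)(O)=O | intermediate
4 | (S)-germacrene A, (S,1E,5E)-1,5-dimethyl-8-(prop-1-en-2-yl)cyclodeca-1,5-diene | C1[C@H](C(C)=C)C/C=C(\C)CC/C=C(\C)C1 | intermediate
5 | (S)-dihydrogermacrene A, (S,1E,5E)-1,5-dimethyl-8-(propan-2-yl)cyclodeca-1,5-diene | C1[C@H](C(C)C)C/C=C(\C)CC/C=C(\C)C1 | intermediate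
6 | (2R,3S,4E,8E)-2-isopropyl-5,9-dimethylcyclodeca-4,8-dien-3-ol (route numbering) | C1[C@H](C(C)C)[C@H](O)/C=C(\C)CC/C=C(\C)C1 | intermediate
7 | (2R,3S,4R,5R,8E)-4,5-epoxy-2-isopropyl-5,9-dimethylcyclodec-8-en-3-ol | C1[C@H](C(C)C)[C@H](O)[C@H]2O[C@]2(C)CC/C=C(\C)C1 | intermediate
8 | (2R,3S,4R,5R,8E,10S)-4,5-epoxy-2-isopropyl-5,9-dimethylcyclodec-8-ene-3,10-diol | C1[C@H](C(C)C)[C@H](O)[C@H]2O[C@]2(C)CC/C=C(\C)[C@H]1O | intermediate
9 | (2R,3S,4R,5R,8E)-4,5-epoxy-3-hydroxy-2-isopropyl-5,9-dimethylcyclodec-8-en-10-one | C1[C@H](C(C)C)[C@H](O)[C@H]2O[C@]2(C)CC/C=C(\C)C1=O | intermediate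
10 | (2R,3S,4R,5R,8E)-4,5-epoxy-2-isopropyl-5,9-dimethyl-3-(triethylsilyloxy)cyclodec-8-en-10-one | C1[C@H](C(C)C)[C@H](O[Si](CC)(CC)CC)[C@H]2O[C@]2(C)CC/C=C(\C)C1=O | intermediate
11 | potassium C1=C10 enolate of 10 | C=1[C@H](C(C)C)[C@H](O[Si](CC)(CC)CC)[C@H]2O[C@]2(C)CC/C=C(\C)C=1[O-].[K+] | intermediate
12 | (1S,2S,3S,4R,5R,8E)-4,5-epoxy-1-hydroxy-2-isopropyl-5,9-dimethyl-3-(triethylsilyloxy)cyclodec-8-en-10-one | O[C@H]1[C@H](C(C)C)[C@H](O[Si](CC)(CC)CC)[C@H]2O[C@]2(C)CC/C=C(\C)C1=O | intermediate
13 | tigloyl chloride, (E)-2-methylbut-2-enoyl chloride | C/C=C(\C)C(Cl)=O | starting material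
14 | (1S,2S,3S,4R,5R,8E)-4,5-epoxy-2-isopropyl-5,9-dimethyl-10-oxo-3-(triethylsilyloxy)cyclodec-8-en-1-yl (E)-2-methylbut-2-enoate | C/C=C(\C)C(=O)O[C@H]1[C@H](C(C)C)[C@H](O[Si](CC)(CC)CC)[C@H]2O[C@]2(C)CC/C=C(\C)C1=O | intermediate
15 | (1S,2R,3S,4R,5R,8E)-4,5-epoxy-3-hydroxy-2-isopropyl-5,9-dimethyl-10-oxocyclodec-8-en-1-yl (E)-2-methylbut-2-enoate | C/C=C(\C)C(=O)O[C@H]1[C@H](C(C)C)[C@H](O)[C@H]2O[C@]2(C)CC/C=C(\C)C1=O | intermediate
16 | (R)-4-benzyl-3-propanoyl-1,3-oxazolidin-2-one | O=C1OC[C@@H](Cc2ccccc2)N1C(=O)CC | starting material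
17 | acetaldehyde | CC=O | starting material
18 | (Z)-dibutylboron enolate of 16 | O=C1OC[C@@H](Cc2ccccc2)N1/C(OB(CCCC)CCCC)=C/C | intermediate
19 | (R)-4-benzyl-3-[(2R,3S)-3-hydroxy-2-methylbutanoyl]-1,3-oxazolidin-2-one | O=C1OC[C@@H](Cc2ccccc2)N1C(=O)[C@H](C)[C@H](C)O | intermediate
20 | (2R,3S)-3-hydroxy-2-methylbutaneperoxoic acid | OOC(=O)[C@H](C)[C@H](C)O | intermediate
21 | (2R,3S)-3-hydroxy-2-methylbutanoic acid | OC(=O)[C@H](C)[C@H](C)O | intermediate
22 | (2R,3S)-3-acetoxy-2-methylbutanoic acid | OC(=O)[C@H](C)[C@H](C)OC(C)=O | intermediate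
23 | (2R,3S)-3-acetoxy-2-methylbutanoyl chloride | ClC(=O)[C@H](C)[C@H](C)OC(C)=O | intermediate
24 | (1S,2R,3S,4R,5R,8E)-4,5-epoxy-2-isopropyl-5,9-dimethyl-1-[(E)-2-methylbut-2-enoyloxy]-10-oxocyclodec-8-en-3-yl (2R,3S)-3-acetoxy-2-methylbutanoate | C/C=C(\C)C(=O)O[C@H]1[C@H](C(C)C)[C@H](OC(=O)[C@H](C)[C@H](C)OC(C)=O)[C@H]2O[C@]2(C)CC/C=C(\C)C1=O | intermediate
25 | CNP0332554.1, (1S,2S,3S,4R,5R,8E,10R)-4,5-epoxy-10-hydroxy-2-isopropyl-5,9-dimethyl-1-[(E)-2-methylbut-2-enoyloxy]cyclodec-8-en-3-yl (2R,3S)-3-acetoxy-2-methylbutanoate | C/C=C(\C)C(=O)O[C@H]1[C@H](C(C)C)[C@H](OC(=O)[C@H](C)[C@H](C)OC(C)=O)[C@H]2O[C@]2(C)CC/C=C(\C)[C@H]1O | target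

**Step count**

Total: 18 steps. Longest linear sequence: 14 steps (steps 1–12, 17, 18); the side chain takes steps 13–16.

**Three steps most likely to fail**

Step 5. What may go wrong: hydrogen abstraction at another allylic methylene (C6, C7, C10) or at a methyl, epoxidation of a ring alkene in place of hydroxylation, or oxygen rebound on the other C3 hydrogen, so that no variant gives 6 cleanly. The fallback sets out from 4 and comes back at 6; it uses the isopropenyl group as a handle for an intramolecular hydrogen transfer. Hydroboration of 4 with 9-BBN, which takes the 1,1-disubstituted alkene first, and oxidation with NaBO3·4H2O would give the primary alcohol F1. Exchange with tBuONO would give the nitrite ester F2. Barton nitrite photolysis (350 nm, benzene, 10 °C) would generate the side-chain alkoxy radical, which abstracts a C3 hydrogen through a six-membered transition state, C3 being its only allylic δ-carbon. Capture of NO at C3 and tautomerisation would give the conjugated oxime F3. Buffered TiCl3/NH4OAc would release the hydroxy enone F4, and TsCl in pyridine would give the tosylate F5. LiBHEt3 would then displace the tosylate, turning the side chain into isopropyl, and reduce the C3 ketone in the 1,2 sense from the open face with the C2 side chain eclipsing the carbonyl, which returns the (3S) alcohol 6.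

Step 7. What may go wrong: hydroxylation at C7 or at the C9 methyl, or over-oxidation, on a substrate that differs from the known ones by its free C3 hydroxyl and the missing lactone. The fallback sets out from 7 and comes back at 9; the C3 hydroxyl itself relays the oxidation. tBuONO would convert 7 into the C3 nitrite F6. Photolysis would give the C3 alkoxy radical, whose only allylic δ-hydrogens are those on C10 (six-membered transition state through C2 and C1). Capture of NO at C10 and tautomerisation would give the enone oxime F7 with the C3 hydroxyl restored. TiCl3/NH4OAc at pH 6 would then give 9, so that steps 7 and 8 are both replaced.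

Step 10. What may go wrong: poor facial selectivity in the oxygen transfer to the macrocyclic enolate, because the open face depends on which ring conformer reacts, besides some γ-deprotonation at C7. The fallback sets out from 10 and comes back at 14; it makes both C1 epimers converge. The (1R)-ketol F8 formed by attack on the other face would be esterified with tiglic acid under Mitsunobu conditions (PPh3, diisopropyl azodicarboxylate, toluene, 0 to 20 °C), which inverts C1 and gives 14 directly, while the (1S)-ketol 12 goes through step 11.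

**Further compounds**

F1 | step 5 | 2-[(1S,3E,7E)-4,8-dimethylcyclodeca-3,7-dien-1-yl]propan-1-ol (both side-chain epimers) | C1[C@H](C(C)CO)C/C=C(\C)CC/C=C(\C)C1
F2 | step 5 | nitrite ester of F1 | C1[C@H](C(C)CON=O)C/C=C(\C)CC/C=C(\C)C1
F3 | step 5 | C3 oxime of the C3-oxo derivative of F1 (route numbering) | C1[C@H](C(C)CO)C(=NO)/C=C(\C)CC/C=C(\C)C1
F4 | step 5 | (2R,4E,8E)-2-(1-hydroxypropan-2-yl)-5,9-dimethylcyclodeca-4,8-dien-3-one (route numbering) | C1[C@H](C(C)CO)C(=O)/C=C(\C)CC/C=C(\C)C1
F5 | step 5 | 4-methylbenzenesulfonate of F4 | C1[C@H](C(C)COS(=O)(=O)c2ccc(C)cc2)C(=O)/C=C(\C)CC/C=C(\C)C1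
F6 | step 7 | C3 nitrite ester of 7 | C1[C@H](C(C)C)[C@H](ON=O)[C@H]2O[C@]2(C)CC/C=C(\C)C1
F7 | step 7 | C10 oxime of 9 | C1[C@H](C(C)C)[C@H](O)[C@H]2O[C@]2(C)CC/C=C(\C)C1=NO
F8 | step 10 | (1R,2S,3S,4R,5R,8E)-4,5-epoxy-1-hydroxy-2-isopropyl-5,9-dimethyl-3-(triethylsilyloxy)cyclodec-8-en-10-one | O[C@@H]1[C@H](C(C)C)[C@H](O[Si](CC)(CC)CC)[C@H]2O[C@]2(C)CC/C=C(\C)C1=O
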